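**Plan**

- Numbering: ring C1' (carbinol), C2' (methyl-bearing alkene carbon), C3', C4' (ketone), C5', C6' (quaternary); chain C1 to C5 on C1'. The retrosynthesis cuts, in this order: the two allyl-masked acids, the glutarate ester C–O bond at the C6' CH2O, C3–C4 (tin/iodine coupling), C4≡C5 (one-carbon homologation of C5), the C1'–OH bond, then C1'–C6' and C2'=C3' together, and last the tether ester and C5'=C6'.
- Enabling feature: C5–C1'–C2'–CH3 is an acetoacetate unit, and C3'–C4'–C5'–C6' with the C6' methyl and CH2O is a 5-oxygenated 4-methylpent-3-en-2-one. CH2O and C5 are cis on the ring, so the two units can be joined first as an ester and the ring system then arises as a γ-lactone fused to the cyclohexenone.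
- Forward order: Wittig, acetoacetylation, then one operation that closes the γ-lactone and the cyclohexenone. The ketone is masked as a silyl ether and C1' is hydroxylated. The lactone is reduced and opened to an alkyne plus CH2OH. Hydrostannation and coupling with a Z-iodobutenoate build the dienoate. The glutarate half-ester (four steps from (R)-mevalonolactone) is attached, then desilylation, MnO2 oxidation and deallylation.
- Stereochemistry: C6' from a chiral primary amine acting on the E-enone (catalyst control). C1' from the cis-fused lactone, which places the hydroxyl cis to the C6' methyl (substrate control). The glutarate carbinol comes from (R)-mevalonolactone with its two arms kept distinct. 2Z comes from anti-hydroiodination and retention in the coupling; 4E from syn-hydrostannation.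

Key step: step 3

Assumption 1: the quinine-derived amine is written for step 3; the sense of induction at C6' must be confirmed on 9, and the quinidine-derived pseudoenantiomer would take its place if the sense proves opposite.
Assumption 2: the carbinol carbon C4' made in step 4 is temporary, is carried as formed (written without a descriptor in 10 to 28) and is erased in step 19.

**Route**

Step 1
Reactants: 1 hydroxyacetone; 2 1-(triphenyl-λ5-phosphanylidene)propan-2-one
Product: 3 (3E)-5-hydroxy-4-methylpent-3-en-2-one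
Conditions: toluene, 85 °C
Reagents that add atoms: none
Why: Wittig olefination of an α-hydroxy ketone with a carbonyl-stabilised ylide should be E-selective (CH2OH trans to the acetyl group), and any Z isomer should drain away as volatile 2,4-dimethylfuran.

Step 2
Reactants: 3 (3E)-5-hydroxy-4-methylpent-3-en-2-one; 4 2,2,6-trimethyl-4H-1,3-dioxin-4-one
Product: 6 (2E)-2-methyl-4-oxopent-2-en-1-yl 3-oxobutanoate, via acetylketene 5 (not isolated)
Conditions: xylene, 130 °C, short reaction time, acetone distilled off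
Reagents that add atoms: none
Why: Thermal retro-hetero-Diels–Alder cleavage of the dioxinone releases acetylketene, which the primary alcohol should trap much faster than the neutral enone can react (acetoacetylation by the dioxinone method).

Step 3
Reactants: 6 (2E)-2-methyl-4-oxopent-2-en-1-yl 3-oxobutanoate
Product: 9 (3aR,7aS)-3a,7-dimethyl-3a,4-dihydro-2-benzofuran-1,5(3H,7aH)-dione, via Michael adduct lactone 7 (not isolated), via ketol 8 (not isolated)
Conditions: 9-amino-9-deoxy-epi-quinine (20 mol %), PhCO2H (40 mol %), toluene, 40 °C, then 70 °C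
Reagents that add atoms: none
Why: Proposed new method: the primary amine should condense with the methyl ketone of 6 to an iminium ion that activates the disubstituted alkene carbon C6', the tethered acetoacetate enol adds there to give 7, and the amine, now as the terminal enamine of the same ketone (through C3'), attacks the acetyl carbonyl C2' to give 8, which loses water to 9; the closest known reaction type is the intermolecular primary-amine-catalysed Michael–aldol (Robinson-type) annulation of β-keto esters with enones, extended here to a tethered β,β-disubstituted acceptor. The γ-lactone closes in a 5-(enolexo)-exo-trig conjugate addition through the s-cis rotamer of the ester, and the cyclohexenone closes in a 6-(enolendo)-exo-trig aldol addition followed by dehydration. The quaternary centre C6' is set by catalyst control, the amine substituent of the iminium ion shielding one face of the E-alkene, while C1', an acidic vinylogous β-keto ester position, settles by equilibration into the cis-fused lactone. The step needs enantioface selection at C6' and aldol regiochemistry in favour of the C2'-methyl enone; the first rests on the single E geometry of 6 and the intramolecular delivery, the second on the fact that only the unconjugated methyl ketone forms a reactive enamine whereas the acetyl group is held as the enolised β-keto lactone. Intramolecularity should offset the low reactivity of a β,β-disubstituted enone, and the irreversible dehydration drains the reversible Michael equilibrium.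

Step 4
Reactants: 9 (3aR,7aS)-3a,7-dimethyl-3a,4-dihydro-2-benzofuran-1,5(3H,7aH)-dione
Product: 10 (3aR,7aS)-5-hydroxy-3a,7-dimethyl-3a,4,5,7a-tetrahydro-2-benzofuran-1(3H)-one
Conditions: NaBH4, CeCl3·7H2O, MeOH, −78 to −20 °C
Reagents that add atoms: none
Why: Luche reduction delivers hydride 1,2 to the enone carbonyl and leaves the lactone untouched; the new C4' carbinol centre is temporary, so either epimer serves.

Step 5
Reactants: 10 (3aR,7aS)-5-hydroxy-3a,7-dimethyl-3a,4,5,7a-tetrahydro-2-benzofuran-1(3H)-one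
Product: 11 (3aR,7aS)-5-[(tert-butyldimethylsilyl)oxy]-3a,7-dimethyl-3a,4,5,7a-tetrahydro-2-benzofuran-1(3H)-one
Conditions: TBSCl, imidazole, DMF, rt
Reagents that add atoms: tert-butyldimethylsilyl chloride, CC(C)(C)[Si](C)(C)Cl
Why: Standard silylation of a secondary allylic alcohol masks the C4' oxygen for the enolate, hydride and coupling steps that follow.

Step 6
Reactants: 11 (3aR,7aS)-5-[(tert-butyldimethylsilyl)oxy]-3a,7-dimethyl-3a,4,5,7a-tetrahydro-2-benzofuran-1(3H)-one
Product: 12 (3aS,7aR)-5-[(tert-butyldimethylsilyl)oxy]-7a-hydroxy-3a,7-dimethyl-3a,4,5,7a-tetrahydro-2-benzofuran-1(3H)-one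
Conditions: KN(SiMe3)2, THF, −78 °C; then 3-phenyl-2-(phenylsulfonyl)oxaziridine, −78 °C; aqueous quench
Reagents that add atoms: 3-phenyl-2-(phenylsulfonyl)oxaziridine, O=S(=O)(c1ccccc1)N1OC1c1ccccc1
Why: Davis α-hydroxylation of a lactone enolate: the potassium dienolate should be attacked at its α-carbon C1', and only attack on the face of the C6' methyl keeps the five-membered lactone cis-fused, so the hydroxyl should end cis to that methyl (the descriptors change only because the priorities change).

Step 7
Reactants: 12 (3aS,7aR)-5-[(tert-butyldimethylsilyl)oxy]-7a-hydroxy-3a,7-dimethyl-3a,4,5,7a-tetrahydro-2-benzofuran-1(3H)-one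
Product: 13 (3aS,7aR)-5-[(tert-butyldimethylsilyl)oxy]-3a,7-dimethyl-1,3,3a,4,5,7a-hexahydro-2-benzofuran-1,7a-diol
Conditions: i-Bu2AlH (2.5 equiv), CH2Cl2, −78 °C; Rochelle salt work-up
Reagents that add atoms: none
Why: Partial reduction of a lactone with i-Bu2AlH at low temperature stops at the aluminium hemiacetal, the first equivalent being consumed by the tertiary hydroxyl.

Step 8
Reactants: 13 (3aS,7aR)-5-[(tert-butyldimethylsilyl)oxy]-3a,7-dimethyl-1,3,3a,4,5,7a-hexahydro-2-benzofuran-1,7a-diol
Product: 14 (1R,6S)-4-[(tert-butyldimethylsilyl)oxy]-1-ethynyl-6-(hydroxymethyl)-2,6-dimethylcyclohex-2-en-1-ol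
Conditions: dimethyl (1-diazo-2-oxopropyl)phosphonate, K2CO3, MeOH, 0 °C to rt
Reagents that add atoms: dimethyl (1-diazo-2-oxopropyl)phosphonate, COP(=O)(OC)C(=[N+]=[N-])C(C)=O
Why: Ohira–Bestmann (Seyferth–Gilbert) homologation of the open hydroxy-aldehyde tautomer of the lactol should give the terminal alkyne and unmask the primary alcohol without touching the fully substituted C1'.

Step 9
Reactants: 14 (1R,6S)-4-[(tert-butyldimethylsilyl)oxy]-1-ethynyl-6-(hydroxymethyl)-2,6-dimethylcyclohex-2-en-1-ol
Product: 15 (1R,6S)-4-[(tert-butyldimethylsilyl)oxy]-6-(hydroxymethyl)-2,6-dimethyl-1-[(E)-2-(tributylstannyl)ethenyl]cyclohex-2-en-1-ol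
Conditions: Bu3SnH, PdCl2(PPh3)2 (3 mol %), THF, 0 °C
Reagents that add atoms: tributyltin hydride, CCCC[SnH](CCCC)CCCC
Why: Palladium-catalysed syn-hydrostannation of a terminal alkyne next to a fully substituted carbinol carbon should place tin at the terminal carbon and give the E-vinylstannane; it is run before any allyl ester is present.

Step 10
Reactants: 16 but-2-ynoic acid
Product: 17 (2Z)-3-iodobut-2-enoic acid
Conditions: aq. HI (57 %), rt
Reagents that add atoms: hydrogen iodide, I
Why: Anti-addition of HI across the ynoic acid gives the Z-β-iodo acid (iodine cis to the carboxyl), the known hydroiodination of 2-alkynoic acids.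

Step 11
Reactants: 17 (2Z)-3-iodobut-2-enoic acid
Product: 18 prop-2-en-1-yl (2Z)-3-iodobut-2-enoate
Conditions: allyl bromide, KHCO3, DMF, rt
Reagents that add atoms: allyl bromide, C=CCBr
Why: Carboxylate O-alkylation under bicarbonate conditions is too mild to isomerise or dehydroiodinate the Z-iodoalkene.

Step 12
Reactants: 15 (1R,6S)-4-[(tert-butyldimethylsilyl)oxy]-6-(hydroxymethyl)-2,6-dimethyl-1-[(E)-2-(tributylstannyl)ethenyl]cyclohex-2-en-1-ol; 18 prop-2-en-1-yl (2Z)-3-iodobut-2-enoate
Product: 19 prop-2-en-1-yl (2Z,4E)-5-[(1R,6S)-4-[(tert-butyldimethylsilyl)oxy]-1-hydroxy-6-(hydroxymethyl)-2,6-dimethylcyclohex-2-en-1-yl]-3-methylpenta-2,4-dienoate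
Conditions: copper thiophene-2-carboxylate Cu(O2CC4H3S) (1.5 equiv), NMP, 0 °C to rt, subdued light
Reagents that add atoms: none
Why: The copper-mediated Stille-type coupling (Liebeskind variant) should join the vinylstannane and the Z-β-iodoenoate with retention at both alkenes and, being free of palladium, leave the allyl ester intact.

Step 13
Reactants: 20 (R)-mevalonolactone
Product: 22 4-methoxybenzyl (3R)-3,5-dihydroxy-3-methylpentanoate, via potassium (R)-mevalonate 21 (not isolated)
Conditions: KOH (1.0 equiv), H2O, rt; evaporate; 4-MeOC6H4CH2Cl, DMF, rt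
Reagents that add atoms: potassium hydroxide, [K+].[OH-]; 4-methoxybenzyl chloride, COc1ccc(CCl)cc1
Why: Saponification of the δ-lactone and carboxylate alkylation should give the acid-labile 4-methoxybenzyl ester and free the primary hydroxyl without touching the stereocentre.

Step 14
Reactants: 22 4-methoxybenzyl (3R)-3,5-dihydroxy-3-methylpentanoate
Product: 24 (3R)-3-hydroxy-5-[(4-methoxyphenyl)methoxy]-3-methyl-5-oxopentanoic acid, via aldehyde 23 (not isolated)
Conditions: TEMPO (cat.), PhI(OAc)2 (2.2 equiv), MeCN/H2O, rt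
Reagents that add atoms: water, O
Why: TEMPO/PhI(OAc)2 oxidation in aqueous acetonitrile takes the primary alcohol through the aldehyde hydrate to the acid and cannot oxidise the tertiary alcohol.

Step 15
Reactants: 24 (3R)-3-hydroxy-5-[(4-methoxyphenyl)methoxy]-3-methyl-5-oxopentanoic acid
Product: 25 1-(4-methoxybenzyl) 5-prop-2-en-1-yl (3R)-3-hydroxy-3-methylpentanedioate
Conditions: allyl bromide, KHCO3, DMF, rt
Reagents that add atoms: allyl bromide, C=CCBr
Why: Carboxylate alkylation with allyl bromide under bicarbonate conditions is too mild for retro-aldol cleavage of the tertiary β-hydroxy diester.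

Step 16
Reactants: 25 1-(4-methoxybenzyl) 5-prop-2-en-1-yl (3R)-3-hydroxy-3-methylpentanedioate
Product: 26 (3S)-3-hydroxy-3-methyl-5-oxo-5-(prop-2-en-1-yloxy)pentanoic acid
Conditions: CF3CO2H, anisole, CH2Cl2, 0 °C
Reagents that add atoms: none
Why: Acidolysis of a 4-methoxybenzyl ester with anisole as cation scavenger leaves the allyl ester in place, and the tertiary alcohol flanked by two carbonyl-bearing methylenes resists ionisation (the descriptor changes only because the priorities change).

Step 17
Reactants: 19 prop-2-en-1-yl (2Z,4E)-5-[(1R,6S)-4-[(tert-butyldimethylsilyl)oxy]-1-hydroxy-6-(hydroxymethyl)-2,6-dimethylcyclohex-2-en-1-yl]-3-methylpenta-2,4-dienoate; 26 (3S)-3-hydroxy-3-methyl-5-oxo-5-(prop-2-en-1-yloxy)pentanoic acid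
Product: 27 prop-2-en-1-yl (2Z,4E)-5-[(1R,6S)-4-[(tert-butyldimethylsilyl)oxy]-1-hydroxy-2,6-dimethyl-6-({[(3R)-3-hydroxy-3-methyl-5-oxo-5-(prop-2-en-1-yloxy)pentanoyl]oxy}methyl)cyclohex-2-en-1-yl]-3-methylpenta-2,4-dienoate
Conditions: EDC·HCl, DMAP, CH2Cl2, 0 °C to rt, subdued light
Reagents that add atoms: none
Why: Carbodiimide/DMAP (Steglich) esterification should acylate only the primary neopentyl-type hydroxyl, since all tertiary alcohols are too hindered to compete.

Step 18
Reactants: 27 the silyl ether triester of step 17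
Product: 28 prop-2-en-1-yl (2Z,4E)-5-[(1R,6S)-1,4-dihydroxy-2,6-dimethyl-6-({[(3R)-3-hydroxy-3-methyl-5-oxo-5-(prop-2-en-1-yloxy)pentanoyl]oxy}methyl)cyclohex-2-en-1-yl]-3-methylpenta-2,4-dienoate
Conditions: HF·pyridine, pyridine, THF, 0 °C to rt
Reagents that add atoms: none
Why: Buffered fluoride cleavage of the secondary silyl ether is near-neutral and should spare the three esters and the acid-sensitive tertiary allylic alcohol.

Step 19
Reactants: 28 the 1,4-diol triester of step 18
Product: 29 prop-2-en-1-yl (2Z,4E)-5-[(1R,6S)-1-hydroxy-2,6-dimethyl-6-({[(3R)-3-hydroxy-3-methyl-5-oxo-5-(prop-2-en-1-yloxy)pentanoyl]oxy}methyl)-4-oxocyclohex-2-en-1-yl]-3-methylpenta-2,4-dienoate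
Conditions: activated MnO2, CH2Cl2, rt, subdued light
Reagents that add atoms: none
Why: Activated MnO2 oxidises the secondary allylic alcohol to the enone chemoselectively, and because the C6' hydroxymethyl oxygen is already acylated no intramolecular oxa-Michael addition to the new enone can follow.

Step 20
Reactants: 29 the enone bis(allyl ester) of step 19
Product: 30 (2Z,4E)-5-[(1R,6S)-6-({[(3R)-4-carboxy-3-hydroxy-3-methylbutanoyl]oxy}methyl)-1-hydroxy-2,6-dimethyl-4-oxocyclohex-2-en-1-yl]-3-methylpenta-2,4-dienoic acid (CNP0183058.1)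
Conditions: Pd(PPh3)4 (5 mol %), morpholine, THF, rt, dark; then aq. citric acid
Reagents that add atoms: none
Why: Pd(PPh3)4-catalysed allyl transfer to morpholine (Tsuji–Trost deallylation) should remove both allyl esters under neutral conditions that keep the base-labile glutarate ester and the 2Z,4E-diene.

**Compound list**

1 | hydroxyacetone (1-hydroxypropan-2-one) | CC(=O)CO | starting material
2 | 1-(triphenyl-λ5-phosphanylidene)propan-2-one | CC(=O)C=P(c1ccccc1)(c1ccccc1)c1ccccc1 | starting material
3 | (3E)-5-hydroxy-4-methylpent-3-en-2-one | OC/C(C)=C/C(C)=O | intermediate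
4 | 2,2,6-trimethyl-4H-1,3-dioxin-4-one | CC1=CC(=O)OC(C)(C)O1 | starting material
5 | acetylketene (not isolated) | CC(=O)C=C=O | intermediate
6 | (2E)-2-methyl-4-oxopent-2-en-1-yl 3-oxobutanoate | CC(=O)CC(=O)OC/C(C)=C/C(C)=O | intermediate
7 | (4R)-3-acetyl-4-methyl-4-(2-oxopropyl)oxolan-2-one (C3 labile, not isolated) | CC(=O)C[C@@]1(C)COC(=O)C1C(C)=O | intermediate
8 | (3aR)-7-hydroxy-3a,7-dimethylhexahydro-2-benzofuran-1,5-dione (ketol, not isolated) | C[C@]12COC(=O)C1C(C)(O)CC(=O)C2 | intermediate
9 | (3aR,7aS)-3a,7-dimethyl-3a,4-dihydro-2-benzofuran-1,5(3H,7aH)-dione (cis-fused) | CC1=CC(=O)C[C@@]2(C)COC(=O)[C@@H]12 | intermediate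
10 | (3aR,7aS)-5-hydroxy-3a,7-dimethyl-3a,4,5,7a-tetrahydro-2-benzofuran-1(3H)-one | CC1=CC(O)C[C@@]2(C)COC(=O)[C@@H]12 | intermediate
11 | (3aR,7aS)-5-[(tert-butyldimethylsilyl)oxy]-3a,7-dimethyl-3a,4,5,7a-tetrahydro-2-benzofuran-1(3H)-one | CC1=CC(O[Si](C)(C)C(C)(C)C)C[C@@]2(C)COC(=O)[C@@H]12 | intermediate
12 | (3aS,7aR)-5-[(tert-butyldimethylsilyl)oxy]-7a-hydroxy-3a,7-dimethyl-3a,4,5,7a-tetrahydro-2-benzofuran-1(3H)-one | CC1=CC(O[Si](C)(C)C(C)(C)C)C[C@@]2(C)COC(=O)[C@@]12O | intermediate
13 | (3aS,7aR)-5-[(tert-butyldimethylsilyl)oxy]-3a,7-dimethyl-1,3,3a,4,5,7a-hexahydro-2-benzofuran-1,7a-diol (lactol, anomers) | CC1=CC(O[Si](C)(C)C(C)(C)C)C[C@@]2(C)COC(O)[C@@]12O | intermediate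
14 | (1R,6S)-4-[(tert-butyldimethylsilyl)oxy]-1-ethynyl-6-(hydroxymethyl)-2,6-dimethylcyclohex-2-en-1-ol | CC1=CC(O[Si](C)(C)C(C)(C)C)C[C@@](C)(CO)[C@@]1(O)C#C | intermediate
15 | (1R,6S)-4-[(tert-butyldimethylsilyl)oxy]-6-(hydroxymethyl)-2,6-dimethyl-1-[(E)-2-(tributylstannyl)ethenyl]cyclohex-2-en-1-ol | CC1=CC(O[Si](C)(C)C(C)(C)C)C[C@@](C)(CO)[C@@]1(O)/C=C/[Sn](CCCC)(CCCC)CCCC | intermediate
16 | but-2-ynoic acid | CC#CC(=O)O | starting material
17 | (2Z)-3-iodobut-2-enoic acid | C/C(I)=C/C(=O)O | intermediate
18 | prop-2-en-1-yl (2Z)-3-iodobut-2-enoate | C/C(I)=C/C(=O)OCC=C | intermediate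
19 | prop-2-en-1-yl (2Z,4E)-5-[(1R,6S)-4-[(tert-butyldimethylsilyl)oxy]-1-hydroxy-6-(hydroxymethyl)-2,6-dimethylcyclohex-2-en-1-yl]-3-methylpenta-2,4-dienoate | CC1=CC(O[Si](C)(C)C(C)(C)C)C[C@@](C)(CO)[C@@]1(O)/C=C/C(C)=C\C(=O)OCC=C | intermediate
20 | (R)-mevalonolactone | O=C1C[C@](C)(O)CCO1 | starting material
21 | potassium (3R)-3,5-dihydroxy-3-methylpentanoate (not isolated) | [K+].[O-]C(=O)C[C@](C)(O)CCO | intermediate
22 | 4-methoxybenzyl (3R)-3,5-dihydroxy-3-methylpentanoate | COc1ccc(COC(=O)C[C@](C)(O)CCO)cc1 | intermediate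
23 | 4-methoxybenzyl (3R)-3-hydroxy-3-methyl-5-oxopentanoate (not isolated) | COc1ccc(COC(=O)C[C@](C)(O)CC=O)cc1 | intermediate
24 | (3R)-3-hydroxy-5-[(4-methoxyphenyl)methoxy]-3-methyl-5-oxopentanoic acid | COc1ccc(COC(=O)C[C@](C)(O)CC(=O)O)cc1 | intermediate
25 | 1-(4-methoxybenzyl) 5-prop-2-en-1-yl (3R)-3-hydroxy-3-methylpentanedioate | COc1ccc(COC(=O)C[C@](C)(O)CC(=O)OCC=C)cc1 | intermediate
26 | (3S)-3-hydroxy-3-methyl-5-oxo-5-(prop-2-en-1-yloxy)pentanoic acid | OC(=O)C[C@](C)(O)CC(=O)OCC=C | intermediate
27 | prop-2-en-1-yl (2Z,4E)-5-[(1R,6S)-4-[(tert-butyldimethylsilyl)oxy]-1-hydroxy-2,6-dimethyl-6-({[(3R)-3-hydroxy-3-methyl-5-oxo-5-(prop-2-en-1-yloxy)pentanoyl]oxy}methyl)cyclohex-2-en-1-yl]-3-methylpenta-2,4-dienoate | CC1=CC(O[Si](C)(C)C(C)(C)C)C[C@@](C)(COC(=O)C[C@](C)(O)CC(=O)OCC=C)[C@@]1(O)/C=C/C(C)=C\C(=O)OCC=C | intermediate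
28 | prop-2-en-1-yl (2Z,4E)-5-[(1R,6S)-1,4-dihydroxy-2,6-dimethyl-6-({[(3R)-3-hydroxy-3-methyl-5-oxo-5-(prop-2-en-1-yloxy)pentanoyl]oxy}methyl)cyclohex-2-en-1-yl]-3-methylpenta-2,4-dienoate | CC1=CC(O)C[C@@](C)(COC(=O)C[C@](C)(O)CC(=O)OCC=C)[C@@]1(O)/C=C/C(C)=C\C(=O)OCC=C | intermediate
29 | prop-2-en-1-yl (2Z,4E)-5-[(1R,6S)-1-hydroxy-2,6-dimethyl-6-({[(3R)-3-hydroxy-3-methyl-5-oxo-5-(prop-2-en-1-yloxy)pentanoyl]oxy}methyl)-4-oxocyclohex-2-en-1-yl]-3-methylpenta-2,4-dienoate | CC1=CC(=O)C[C@@](C)(COC(=O)C[C@](C)(O)CC(=O)OCC=C)[C@@]1(O)/C=C/C(C)=C\C(=O)OCC=C | intermediate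
30 | (2Z,4E)-5-[(1R,6S)-6-({[(3R)-4-carboxy-3-hydroxy-3-methylbutanoyl]oxy}methyl)-1-hydroxy-2,6-dimethyl-4-oxocyclohex-2-en-1-yl]-3-methylpenta-2,4-dienoic acid | CC1=CC(=O)C[C@@](C)(COC(=O)C[C@](C)(O)CC(=O)O)[C@@]1(O)/C=C/C(C)=C\C(=O)O | target

**Step count and risks**

Total step count: 20. Longest linear sequence: 14 steps (steps 1 to 9, 12, 17 to 20). The iodoester branch (steps 10, 11) and the glutarate branch (steps 13 to 16) are convergent.

Steps most likely to fail:

1. Step 3. The tethered Michael addition may be slow because the ester must reach its s-cis rotamer and the acceptor carbon is fully substituted. The amine may be held back as an enaminone of the acetoacetate, and face selection at C6' may be poor. Fallback from 6, with known chemistry and without asymmetric induction: Cs2CO3 in MeCN at rt should close the lactone by base-mediated intramolecular Michael addition to give racemic 3-acetyl-4-methyl-4-(2-oxopropyl)oxolan-2-one F1. Pyrrolidine/AcOH in toluene at 80 °C (aldol condensation of the Robinson type) should then give the racemic cis-fused enone lactone F2. Preparative chromatography on a cellulose-based chiral stationary phase separates the antipodes; the (3aS,7aR)-enantiomer F3 is set aside and the other is 9, where the route is rejoined.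

2. Step 6. The oxidant may attack the γ-carbon of the dienolate, silanolate may be lost by 1,4-elimination, or approach to the hindered α-carbon may be too slow. Fallback from 9: oxygen is introduced at the enone stage, where the C1' hydrogen is the most acidic in the molecule. DBU, O2 and P(OEt)3 in MeCN at 0 °C (autoxidation of the extended enolate, the known γ-hydroxylation of enones) should give (3aS,7aR)-7a-hydroxy-3a,7-dimethyl-3a,4-dihydro-2-benzofuran-1,5(3H,7aH)-dione F4. Luche reduction then gives (3aS,7aR)-5,7a-dihydroxy-3a,7-dimethyl-3a,4,5,7a-tetrahydro-2-benzofuran-1(3H)-one F5, and TBSCl/imidazole silylates only the secondary hydroxyl, returning to 12.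

3. Step 8. The lactol may open too little to the hindered aldehyde, and under carbonate/methanol the tertiary α-hydroxy aldehyde may undergo α-ketol rearrangement before homologation. Fallback from 13: Takai iodo-olefination (CrCl2, CHI3, THF/dioxane, rt), which is non-basic, should give (1R,6S)-4-[(tert-butyldimethylsilyl)oxy]-6-(hydroxymethyl)-1-[(E)-2-iodoethenyl]-2,6-dimethylcyclohex-2-en-1-ol F6. Stannylation with Bu3SnSnBu3 and PdCl2(PPh3)2 in THF then returns to 15.

**Further compounds**

F1 | step 3 | racemic 3-acetyl-4-methyl-4-(2-oxopropyl)oxolan-2-one | CC(=O)C[C@@]1(C)COC(=O)C1C(C)=O.CC(=O)C[C@]1(C)COC(=O)C1C(C)=O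
F2 | step 3 | racemic cis-fused 3a,7-dimethyl-3a,4-dihydro-2-benzofuran-1,5(3H,7aH)-dione | CC1=CC(=O)C[C@@]2(C)COC(=O)[C@@H]12.CC1=CC(=O)C[C@]2(C)COC(=O)[C@H]12
F3 | step 3 | (3aS,7aR)-3a,7-dimethyl-3a,4-dihydro-2-benzofuran-1,5(3H,7aH)-dione (separated antipode of 9) | CC1=CC(=O)C[C@]2(C)COC(=O)[C@H]12
F4 | step 6 | (3aS,7aR)-7a-hydroxy-3a,7-dimethyl-3a,4-dihydro-2-benzofuran-1,5(3H,7aH)-dione | CC1=CC(=O)C[C@@]2(C)COC(=O)[C@@]12O
F5 | step 6 | (3aS,7aR)-5,7a-dihydroxy-3a,7-dimethyl-3a,4,5,7a-tetrahydro-2-benzofuran-1(3H)-one | CC1=CC(O)C[C@@]2(C)COC(=O)[C@@]12O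
F6 | step 8 | (1R,6S)-4-[(tert-butyldimethylsilyl)oxy]-6-(hydroxymethyl)-1-[(E)-2-iodoethenyl]-2,6-dimethylcyclohex-2-en-1-ol | CC1=CC(O[Si](C)(C)C(C)(C)C)C[C@@](C)(CO)[C@@]1(O)/C=C/I
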